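Assumption: ring atoms are numbered as a spiro[5.5]undecane, ring A = C1–C5 (C1 vinyl methyl, C3 oxygen, C4 bromine, C5 gem-dimethyl), spiro carbon = C6, ring B = C7–C11 (C9 = CBrMe, C10 = CHCl). On this numbering the target is (3S,4R,6R,9S,10S), and the same numbers are used for all intermediates.

**Retrosynthetic overview**
1. Target 22 ⇐ enone 19: the ring-A bromohydrin is made last (α′-bromination at C4, then 1,2-reduction at C3).
2. 19 ⇐ cis-9,10-diol 15: the trans C9–Br/C10–Cl pair comes from the cyclic sulfate (chloride at C10 with inversion, then bromide at C9 with retention through the chloronium).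
3. Ring B ⇐ C9–C10 bond: the aldehyde carbon of keto-aldehyde 11 is turned into a carbon nucleophile (samarium ketyl, a reversed-polarity d1 carbon) and joined to the methyl-ketone carbon, two carbons that are both normally electrophilic.
4. 11 ⇐ diene 10 (cleavage of both terminal alkenes) ⇐ enol carbonate 9: a Pd-catalysed enantioselective decarboxylative allylation sets the quaternary (later spiro) carbon C6.
5. Ring order: ring A comes intact from dimedone; ring B is closed second, in step 6.

**Route**

Step 1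
Reactants: 1 5,5-dimethylcyclohexane-1,3-dione (dimedone); 2 2-methylpropan-1-ol
Product: 3 3-(2-methylpropoxy)-5,5-dimethylcyclohex-2-en-1-one
Conditions: TsOH·H2O (cat.), toluene, reflux, Dean–Stark
Reagents that add atoms: 2-methylpropan-1-ol (2), CC(C)CO
Why: Acid-catalysed vinylogous esterification of the symmetric dione, driven by azeotropic removal of water; no stereocentre.

Step 2
Reactants: 3 3-(2-methylpropoxy)-5,5-dimethylcyclohex-2-en-1-one; 4 4-bromo-2-methylbut-1-ene
Product: 6 rac-3-(2-methylpropoxy)-5,5-dimethyl-6-(3-methylbut-3-en-1-yl)cyclohex-2-en-1-one, via lithium enolate 5 (not isolated)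
Conditions: lithium diisopropylamide, THF, −78 °C; then 4, DMPU, −78 → 23 °C
Reagents that add atoms: 4-bromo-2-methylbut-1-ene (4), C=C(C)CCBr
Why: Stork–Danheiser α′-alkylation, kinetic deprotonation at C6 then SN2 on the primary bromide; the C6 stereocentre is racemic and is erased in step 3.

Step 3
Reactants: 6 rac-3-(2-methylpropoxy)-5,5-dimethyl-6-(3-methylbut-3-en-1-yl)cyclohex-2-en-1-one; 7 allyl chloroformate
Product: 9 [3,3-dimethyl-2-(3-methylbut-3-en-1-yl)-5-(2-methylpropoxy)cyclohexa-1,5-dien-1-yl] prop-2-en-1-yl carbonate, via lithium enolate 8 (not isolated)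
Conditions: lithium diisopropylamide, TMEDA, THF, −78 °C; then 7, −78 → 0 °C
Reagents that add atoms: allyl chloroformate (7), C=CCOC(=O)Cl
Why: Kinetic α′-deprotonation at the C6 methine and O-acylation of the hindered tetrasubstituted enolate by the hard chloroformate give the allyl enol carbonate; C6 becomes sp2, so no stereocentre.

Step 4
Reactants: 9 [3,3-dimethyl-2-(3-methylbut-3-en-1-yl)-5-(2-methylpropoxy)cyclohexa-1,5-dien-1-yl] prop-2-en-1-yl carbonate
Product: 10 (6S)-3-(2-methylpropoxy)-5,5-dimethyl-6-(3-methylbut-3-en-1-yl)-6-(prop-2-en-1-yl)cyclohex-2-en-1-one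
Conditions: Pd2(dba)3 (5 mol %), (R)-(CF3)3-t-BuPHOX (12.5 mol %), toluene, 40 °C
Reagents that add atoms: none
Why: Tsuji-type decarboxylative asymmetric allylic alkylation, in which zerovalent palladium ionises the allyl carbonate, CO2 is lost and the ligand-bound allyl is delivered to one enolate face; the (R)-ligand is chosen by analogy with the known facial sense for 2-alkylcyclohexanone enolates to give 6S (if the sense is opposite, the (S)-ligand is used), and the electron-poor ligand is the one suited to this gem-dimethyl-flanked enolate.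

Step 5
Reactants: 10 (6S)-3-(2-methylpropoxy)-5,5-dimethyl-6-(3-methylbut-3-en-1-yl)-6-(prop-2-en-1-yl)cyclohex-2-en-1-one
Product: 11 2-[(1S)-6,6-dimethyl-4-(2-methylpropoxy)-2-oxo-1-(3-oxobutyl)cyclohex-3-en-1-yl]acetaldehyde
Conditions: OsO4 (2 mol %), NaIO4, 2,6-lutidine, dioxane/H2O, 23 °C
Reagents that add atoms: sodium periodate, [Na+].[O-]I(=O)(=O)=O (carbonyl oxygens, relayed through catalytic OsO4)
Why: Lemieux–Johnson cleavage, in which the two unhindered terminal alkenes react far faster with OsO4 than the deactivated trisubstituted vinylogous-ester alkene, giving the methyl ketone and the aldehyde; C6 is untouched.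

Step 6
Reactants: 11 2-[(1S)-6,6-dimethyl-4-(2-methylpropoxy)-2-oxo-1-(3-oxobutyl)cyclohex-3-en-1-yl]acetaldehyde
Product: 13 (6S,9S,10R)-9,10-dihydroxy-5,5,9-trimethyl-3-(2-methylpropoxy)spiro[5.5]undec-2-en-1-one, via samarium ketyl 12 (not isolated)
Conditions: SmI2 (2.5 equiv), t-BuOH, THF, −78 → 23 °C; aq. NH4Cl
Reagents that add atoms: none
Why: Intramolecular pinacol coupling, in which divalent samarium reduces the aldehyde to an O-bound ketyl whose carbon, now a nucleophile instead of an electrophile, adds 6-exo to the methyl ketone; one trivalent samarium bridges both oxygens so the diol is cis, and the chair transition state with the C9 methyl and the CMe2 arm of C6 equatorial puts both oxygens anti to the axial C1 arm, which gives 9S,10R.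

Step 7
Reactants: 13 (6S,9S,10R)-9,10-dihydroxy-5,5,9-trimethyl-3-(2-methylpropoxy)spiro[5.5]undec-2-en-1-one
Product: 15 (6S,9S,10R)-9,10-dihydroxy-1,5,5,9-tetramethylspiro[5.5]undec-1-en-3-one, via lithium alkoxide 14 (not isolated)
Conditions: MeLi (5 equiv), THF, −78 → 0 °C; then 1 M HCl, 23 °C
Reagents that add atoms: methyllithium, [Li]C; water, O
Why: 1,2-addition of MeLi to the vinylogous-ester carbonyl and acid-promoted Stork–Danheiser transposition (loss of the tertiary allylic hydroxyl, hydrolysis of the enol ether) give the β-methyl enone; the extra MeLi only deprotonates the diol and no stereocentre is affected.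

Step 8
Reactants: 15 (6S,9S,10R)-9,10-dihydroxy-1,5,5,9-tetramethylspiro[5.5]undec-1-en-3-one
Product: 17 (6S,9S,10R)-1,5,5,9-tetramethyl-3-oxospiro[5.5]undec-1-ene-9,10-diyl cyclic sulfate, via cyclic sulfite 16 (not isolated)
Conditions: SOCl2, Et3N, CH2Cl2, 0 °C; then RuCl3 (cat.), NaIO4, MeCN/H2O, 0 °C
Reagents that add atoms: thionyl chloride, O=S(Cl)Cl; sodium periodate, [Na+].[O-]I(=O)(=O)=O
Why: Cyclic sulfate formation from a cis-1,2-diol (sulfite closure, then catalytic ruthenium tetroxide oxidation at sulfur), which the electron-poor enone alkene survives; no stereocentre is touched.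

Step 9
Reactants: 17 (6S,9S,10R)-1,5,5,9-tetramethyl-3-oxospiro[5.5]undec-1-ene-9,10-diyl cyclic sulfate
Product: 19 (6S,9S,10S)-9-bromo-10-chloro-1,5,5,9-tetramethylspiro[5.5]undec-1-en-3-one, via sulfate monoester 18 (not isolated)
Conditions: n-Bu4NCl, CH2Cl2, 35 °C; then HBr (33% in AcOH), 0 °C
Reagents that add atoms: tetrabutylammonium chloride, CCCC[N+](CCCC)(CCCC)CCCC.[Cl-]; hydrogen bromide, Br
Why: Proposed new method: chloride opens the cyclic sulfate by SN2 at the secondary C10 with inversion (epoxide-like, diaxial opening), and the resulting tertiary C9 sulfate, once protonated, ionises with help from the now antiperiplanar chlorine to a chloronium ion that bromide opens at the tertiary carbon, so C9 is substituted with net retention and Br ends trans to Cl; the closest known reactions are nucleophilic opening of cyclic sulfates and SN1 substitution of tertiary alcohols by HBr with neighbouring-halogen participation.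

Step 10
Reactants: 19 (6S,9S,10S)-9-bromo-10-chloro-1,5,5,9-tetramethylspiro[5.5]undec-1-en-3-one
Product: 21 (4R,6R,9S,10S)-4,9-dibromo-10-chloro-1,5,5,9-tetramethylspiro[5.5]undec-1-en-3-one, via lithium enolate 20 (not isolated)
Conditions: LiN(SiMe3)2 (1.05 equiv), THF, −78 °C; then N-bromosuccinimide, −78 °C
Reagents that add atoms: N-bromosuccinimide, O=C1CCC(=O)N1Br
Why: Kinetic α′-deprotonation of the enone to the cross-conjugated enolate and electrophilic bromination; Br enters C4 axially, anti to the axial C5 methyl, in the half-chair whose pseudo-axial ring-B methylene is C11, which gives 4R (substrate control from a remote bias, so the ratio must be determined), and at −78 °C the base is consumed by the ketone before it can eliminate the tertiary bromide.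

Step 11
Reactants: 21 (4R,6R,9S,10S)-4,9-dibromo-10-chloro-1,5,5,9-tetramethylspiro[5.5]undec-1-en-3-one
Product: 22 (3S,4R,6R,9S,10S)-4,9-dibromo-10-chloro-1,5,5,9-tetramethylspiro[5.5]undec-1-en-3-ol
Conditions: i-Bu2AlH, CH2Cl2, −78 °C; aq. potassium sodium tartrate
Reagents that add atoms: none
Why: 1,2-reduction of the enone, in which the axial C5 methyl (1,3 to the carbonyl) blocks axial approach so hydride enters equatorially and gives the axial 3S alcohol cis to the equatorial C4 bromide; the alkyl halides are inert to i-Bu2AlH at −78 °C.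

**Compound list**

1 | 5,5-dimethylcyclohexane-1,3-dione (dimedone) | O=C1CC(=O)CC(C)(C)C1 | starting material
2 | 2-methylpropan-1-ol | CC(C)CO | starting material
3 | 3-(2-methylpropoxy)-5,5-dimethylcyclohex-2-en-1-one | CC(C)COC1=CC(=O)CC(C)(C)C1 | intermediate
4 | 4-bromo-2-methylbut-1-ene | C=C(C)CCBr | starting material
5 | lithium 3,3-dimethyl-5-(2-methylpropoxy)cyclohexa-1,5-dien-1-olate (enolate of 3) | [Li+].[O-]C1=CC(C)(C)CC(OCC(C)C)=C1 | intermediate (not isolated)
6 | rac-3-(2-methylpropoxy)-5,5-dimethyl-6-(3-methylbut-3-en-1-yl)cyclohex-2-en-1-one | C=C(C)CCC1C(=O)C=C(OCC(C)C)CC1(C)C | intermediate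
7 | allyl chloroformate (prop-2-en-1-yl carbonochloridate) | C=CCOC(=O)Cl | starting material
8 | lithium 3,3-dimethyl-2-(3-methylbut-3-en-1-yl)-5-(2-methylpropoxy)cyclohexa-1,5-dien-1-olate (enolate of 6) | [Li+].[O-]C1=C(CCC(C)=C)C(C)(C)CC(OCC(C)C)=C1 | intermediate (not isolated)
9 | [3,3-dimethyl-2-(3-methylbut-3-en-1-yl)-5-(2-methylpropoxy)cyclohexa-1,5-dien-1-yl] prop-2-en-1-yl carbonate | C=CCOC(=O)OC1=C(CCC(C)=C)C(C)(C)CC(OCC(C)C)=C1 | intermediate
10 | (6S)-3-(2-methylpropoxy)-5,5-dimethyl-6-(3-methylbut-3-en-1-yl)-6-(prop-2-en-1-yl)cyclohex-2-en-1-one | O=C1C=C(OCC(C)C)CC(C)(C)[C@@]1(CC=C)CCC(C)=C | intermediate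
11 | 2-[(1S)-6,6-dimethyl-4-(2-methylpropoxy)-2-oxo-1-(3-oxobutyl)cyclohex-3-en-1-yl]acetaldehyde | O=C1C=C(OCC(C)C)CC(C)(C)[C@@]1(CC=O)CCC(C)=O | intermediate
12 | O-(diiodosamarium) ketyl of 11 (radical at the former aldehyde carbon C10) | O=C1C=C(OCC(C)C)CC(C)(C)[C@@]1(C[CH]O[Sm](I)I)CCC(C)=O | intermediate (not isolated)
13 | (6S,9S,10R)-9,10-dihydroxy-5,5,9-trimethyl-3-(2-methylpropoxy)spiro[5.5]undec-2-en-1-one | O=C1C=C(OCC(C)C)CC(C)(C)[C@@]12CC[C@](C)(O)[C@H](O)C2 | intermediate
14 | lithium alkoxide from 1,2-addition of MeLi to C1 of 13 (C1 epimers) | CC1([O-])C=C(OCC(C)C)CC(C)(C)[C@@]12CC[C@](C)(O)[C@H](O)C2.[Li+] | intermediate (not isolated)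
15 | (6S,9S,10R)-9,10-dihydroxy-1,5,5,9-tetramethylspiro[5.5]undec-1-en-3-one | CC1=CC(=O)CC(C)(C)[C@@]12CC[C@](C)(O)[C@H](O)C2 | intermediate
16 | 9,10-cyclic sulfite of 15 (epimers at sulfur) | CC1=CC(=O)CC(C)(C)[C@@]12CC[C@]3(C)OS(=O)O[C@@H]3C2 | intermediate (not isolated)
17 | (6S,9S,10R)-1,5,5,9-tetramethyl-3-oxospiro[5.5]undec-1-ene-9,10-diyl cyclic sulfate | CC1=CC(=O)CC(C)(C)[C@@]12CC[C@]3(C)OS(=O)(=O)O[C@@H]3C2 | intermediate
18 | tetrabutylammonium (6S,9S,10S)-10-chloro-1,5,5,9-tetramethyl-3-oxospiro[5.5]undec-1-en-9-yl sulfate | CC1=CC(=O)CC(C)(C)[C@@]12CC[C@](C)(OS(=O)(=O)[O-])[C@@H](Cl)C2.CCCC[N+](CCCC)(CCCC)CCCC | intermediate (not isolated)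
19 | (6S,9S,10S)-9-bromo-10-chloro-1,5,5,9-tetramethylspiro[5.5]undec-1-en-3-one | CC1=CC(=O)CC(C)(C)[C@@]12CC[C@](C)(Br)[C@@H](Cl)C2 | intermediate
20 | lithium cross-conjugated (C3–O, C3=C4) enolate of 19 | CC1=CC([O-])=CC(C)(C)[C@@]12CC[C@](C)(Br)[C@@H](Cl)C2.[Li+] | intermediate (not isolated)
21 | (4R,6R,9S,10S)-4,9-dibromo-10-chloro-1,5,5,9-tetramethylspiro[5.5]undec-1-en-3-one | CC1=CC(=O)[C@H](Br)C(C)(C)[C@@]12CC[C@](C)(Br)[C@@H](Cl)C2 | intermediate
22 | (3S,4R,6R,9S,10S)-4,9-dibromo-10-chloro-1,5,5,9-tetramethylspiro[5.5]undec-1-en-3-ol | CC1=C[C@H](O)[C@H](Br)C(C)(C)[C@@]12CC[C@](C)(Br)[C@@H](Cl)C2 | target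

**Step count**
Total steps: 11. Longest linear sequence: 11 (fully linear from dimedone).

**Three steps most likely to fail, with fallbacks**

Step 9. The SN2 opening at C10 is hindered (axial approach, syn to the C1 arm), and the exchange at C9 can be diverted to elimination or ring contraction. Fallback: set out from 17, open it with n-Bu4NCl and hydrolyse the sulfate ester (cat. H2SO4, H2O/THF) to the chlorohydrin (6S,9S,10S)-10-chloro-9-hydroxy-1,5,5,9-tetramethylspiro[5.5]undec-1-en-3-one F2. Dehydrate F2 by anti elimination (POCl3, pyridine; only C8–H and the methyl hydrogens are available, not C10–H) to the allylic chloride (6S,10S)-10-chloro-1,5,5,9-tetramethylspiro[5.5]undeca-1,8-dien-3-one F3. Then add HBr in the Markovnikov sense (proton to C8, bromide to the chlorine-bridged C9 cation, anti to Cl). This comes back to the route at 19.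

Step 6. Simple reduction of the aldehyde, aldol closure of the 1,6-keto-aldehyde, or the wrong facial sense would each cost material. Fallback: set out from 10 and close ring B by ring-closing metathesis (second-generation Grubbs catalyst, CH2Cl2, 40 °C) to the spiro diene (6S)-5,5,9-trimethyl-3-(2-methylpropoxy)spiro[5.5]undeca-2,9-dien-1-one F1. Then dihydroxylate the ring-B alkene (OsO4 cat., N-methylmorpholine N-oxide, acetone/H2O) from the face anti to the axial C1 arm. This comes back to the route at 13.

Step 10. The facial choice at C4 rests on a remote bias from ring B, and the tertiary bromide must survive the base. Fallback: set out from 19 and brominate under acidic, equilibrating conditions (CuBr2, EtOAc/CHCl3, reflux; enol mechanism, no base). This gives 21 together with its C4 epimer (4S,6R,9S,10S)-4,9-dibromo-10-chloro-1,5,5,9-tetramethylspiro[5.5]undec-1-en-3-one F4. Reduce the interconverting pair under dynamic kinetic resolution with a catalyst that fixes C3 as S (RuCl(p-cymene)[TsDPEN] of the hand found to do so, HCO2H/Et3N), so that both epimers funnel to the cis-bromohydrin. This comes back to the route at the target 22.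

**Further compounds**

F1 | step 6 | (6S)-5,5,9-trimethyl-3-(2-methylpropoxy)spiro[5.5]undeca-2,9-dien-1-one | O=C1C=C(OCC(C)C)CC(C)(C)[C@@]12CCC(C)=CC2
F2 | step 9 | (6S,9S,10S)-10-chloro-9-hydroxy-1,5,5,9-tetramethylspiro[5.5]undec-1-en-3-one | CC1=CC(=O)CC(C)(C)[C@@]12CC[C@](C)(O)[C@@H](Cl)C2
F3 | step 9 | (6S,10S)-10-chloro-1,5,5,9-tetramethylspiro[5.5]undeca-1,8-dien-3-one | CC1=CC(=O)CC(C)(C)[C@@]12CC=C(C)[C@@H](Cl)C2
F4 | step 10 | (4S,6R,9S,10S)-4,9-dibromo-10-chloro-1,5,5,9-tetramethylspiro[5.5]undec-1-en-3-one | CC1=CC(=O)[C@@H](Br)C(C)(C)[C@@]12CC[C@](C)(Br)[C@@H](Cl)C2
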